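**Late times.** At late times I look for a ceiling first. In Tuesday's run, target and substrate add up to 100% at the last reading, so I count one substrate lost per target made. If one reagent goes with each substrate, then substrate is the limiting reagent: Tuesday's flask holds 0.90 M of reagent against 0.30 M, and north-east holds 0.900 M against 0.45 M. I expect both flasks to climb towards their whole substrate charge. The open question is how fast.

in all of them: catalyst 0.77 mM

|  | substrate | reagent | added ligand | remark | time |
|---|---|---|---|---|---|
| Tuesday's | 0.30 M | 0.90 M | 0.20 mM | run made earlier |  |
| north-east | 0.45 M | 0.900 M | 0.20 mM |  | 4.0 h |
| south-east | 0.45 M | 0.900 M | 0.40 mM |  | 4.0 h |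
| west | 0.45 M | 0.900 M | 0.80 mM |  | 4.0 h |
| south | 0.45 M | 0.900 M | 1.5 mM |  | 4.0 h |

Tuesday's run (percent of the substrate charged)

| time / h | target / % | substrate / % |
|---|---|---|
| 0.200 | 1.8 | 97.6 |
| 0.333 | 3.5 | 95.7 |
| 0.500 | 4.7 | 95.1 |
| 0.833 | 8.3 | 92.2 |
| 1.33 | 12.1 | 86.8 |
| 2.50 | 22.1 | 78.0 |

(scatter of a reading: 0.5 percentage points)

- no earlier run changes the charge of added ligand; that part of a forecast is a guess
- "hardly changes" means that all values lie within two and a half points (for a concentration: within two and a half percent of the largest)

* amount of target at the end, in percent of the substrate charged for north-east, south-east, west, south, in this order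
* how that number moves from the first to the last of them (rises all the way / falls all the way / falls, then rises / rises, then falls / hardly changes)

**The neighbour.** North-east has Tuesday's catalyst, reagent and added ligand, but more substrate. Tuesday's last reading gives 0.0994 h⁻¹. This is the fractional rate, the logarithm of charged over remaining substrate, divided by the time. It is the pseudo-first-order constant. If [substrate] does not enter it, north-east loses the same share per hour, and after 4.0 h it holds 32.8% of target. Its reagent is used up faster relative to its charge, so I read my figure as slightly high. No run varies the added ligand, so I give no number for the other flasks.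

**The forecast.** The forecast reads 29%, 33%, 36%, 31%, and its shape is rises, then falls. Past the peak it expects that “excess may then block sites”. Its first value stands below my figure.

**The flask.** The flasks give 31.5%, 25.1%, 14.3%, 6.12%. The shape is falls all the way.

    substrate + reagent + catalyst → catalyst + target (k = 0.0530 L² mol⁻² s⁻¹)
    catalyst + added ligand ⇌ idle complex, settled at all times (K = 8800 L mol⁻¹)

**Held catalyst.** Target falls down the row because added ligand holds catalyst as idle complex and because the time given is 4.0 h, against ten times as long, 40.0 h, when south holds 43.1%. Without that joining, south reaches 37.7%. The rate law contains free [catalyst], and south keeps 12.1% free where north-east keeps 78.2%. Tuesday's charges of catalyst and added ligand are north-east's, so I scale 0.0994 h⁻¹ by that ratio. For south this gives 0.0154 h⁻¹, which means 5.98% of target after 4.0 h. South stands at 6.12%.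

The readings were generated by integration with made-up constants, noise included.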